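## The problem

The target is a biflavonoid in which C3 of a naringenin-type flavanone (rings A, B and C) is bonded directly to C3'' of an apigenin-type flavone. The central C3–C3'' bond therefore joins an sp3 carbon, flanked by a ketone and an aryl-bearing carbinol carbon, to a fully substituted sp2 carbon of a chromone. Ring C holds the only two stereocentres, C2 (S) and C3 (R), which are trans. C3 is alpha to the C4 ketone and epimerisable, and with the C2 aryl group equatorial it should settle trans (diequatorial); C2 can thus control C3 but not the reverse, and the stereochemical problem reduces to the absolute configuration at C2. C2 is fragile: the O1–C2 bond is the beta bond of a ketone (retro-oxa-Michael opening under base, helped by the free 5-OH and 4'-OH) and also a para-oxygenated benzylic aryl ether (ionisation under strong Lewis acids). Every operation after ring C closure, including the unmasking of the phenols, must therefore be close to neutral, which speaks for benzyl ethers and hydrogenolysis and against methyl ethers and boron tribromide. The feature that opens a short route is ring A: it is a phloroglucinol whose C4a carries the acyl carbon C4, the oxygen pattern of a folded tetraketide. Its six carbons can be drawn from C1 to C6 of a 3,5,7-triketo ester whose C7 carbonyl becomes C4; the symmetric phloroglucinol then lets either ortho hydroxyl close ring C, and all three ring A hydroxyls arrive unprotected.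

## Retrosynthesis

**Deprotection.** Target 17 is traced to its tetrabenzyl ether 16 by cutting four O–benzyl bonds (ring B 4'-O and the three flavone oxygens). Hydrogenolysis is neutral, so neither C2 nor C3 is put at risk. Methyl ethers would have required a boron trihalide on a finished, ionisable flavanone.

**Ring C.** In 16 the O1–C2 bond is cut, which leads to the 2',4',6'-trihydroxychalcone 15. This cut creates both stereocentres in one event (C2 by the catalyst, C3 by equilibration) and asks only for face selection in a 6-endo oxa-Michael addition. The neighbouring cut at C3–C3'' would require a hindered sp3–sp2 coupling next to an enolisable ketone. Because 15 is symmetric in ring A, no differentiation of its hydroxyls is needed.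

**Ring A (key disconnection).** The C4a–C5 bond of 15 is cut to unfold ring A into the triketo ester 13, passing through the cyclohexane-1,3,5-trione tautomer 14. Against the alternative of acylating phloroglucinol with a hindered, alpha-branched acryloyl electrophile under Lewis acid (which would endanger the benzyl ethers), the Claisen folding works under alkoxide and delivers ring A with its three hydroxyls free. The forward step must fold in the Claisen mode (C6 onto C1) and not in the aldol mode (C2 onto C7).

**The chain.** The C6–C7 bond of 13 is cut to give the acyl imidazole 10 and the trianion of methyl 3,5-dioxohexanoate 12, which comes in one step from dehydroacetic acid 11. The acyl partner 10 has no alpha hydrogen, so only 1,2-addition at the terminal carbanion of 12 is asked for.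

**The alkene.** Compound 10 is the activated form of the acrylic acid 9. Its C=C bond is cut in the Perkin sense to the flavon-3-ylacetic acid 7 and 4-(benzyloxy)benzaldehyde 8. The Perkin condensation gives the E acid, with carbonyl trans to the beta-aryl group as in a natural chalcone.

**The flavone.** Acid 7 is reached through its tert-butyl ester 6 by cutting the pyranone O1''–C2'' bond (cyclodehydration), which leads to the 2-substituted 1,3-diketone 5. The C3''–CH2 bond of 5 is cut to the diketone 3 and tert-butyl bromoacetate 4, and 3 is cut to the commercial acetophenone 1 and 4-(benzyloxy)benzoyl chloride 2. This uses only enolate acylation and alkylation and avoids Lewis-acid acylations that benzyl ethers would not survive.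

## Roads not taken

**Alternative 1:** The cut is C3–C4 of ring C. A chiral triazolium-derived carbene would turn the aldehyde of the ether A2 into its Breslow intermediate, which adds to C3 of the tethered alkylidene 1,3-diketone to give chromanone A1 (intramolecular Stetter reaction). The same diketone is later cyclodehydrated to the flavone.
- Merits: the asymmetric intramolecular Stetter closure to chroman-4-ones is a well-developed reaction class with reliably high enantiocontrol, arguably better precedented than the ring-closing step chosen here. The diketone serves twice, as activator and as flavone precursor.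
- Weak points: in the known chromanone cases the carbon next to oxygen is a methylene. Here it is the C2 stereocentre, a para-methoxybenzylic, allylic aryl ether next to a strong acceptor, which must be made enantioenriched beforehand and is prone to ionisation. The catalyst then controls C3, the centre that equilibrates anyway. A1 still carries seven methyl ethers and an acetal, so the harsh dealkylation falls on the finished flavanone.
- Comparison: the chosen plan sets against the better-precedented asymmetric step a direct setting of C2, a ring A that needs no deprotection, and a neutral final step.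

**Alternative 2:** The cut is O1–C2, as in the chosen plan, but from the saturated dihydrochalcone A4. Anodic oxidation of its ring B phenol would give a para-quinone methide, to which the ortho hydroxyl of ring A adds under a chiral phosphoric acid to give A3.
- Merits: A4 is stable, whereas chalcone 15 must be handled cold and acidic. Ion pairing of a chiral phosphate with a quinone methide may well give higher selectivity than an amine-thiourea on an unactivated enone. No chemical oxidant is needed.
- Weak points: A4 contains several electron-rich rings (the dimethoxyphenol ring A and the flavone) that compete at the anode. The quinone methide has an acidic hydrogen at C3 and should tautomerise to the 4-hydroxychalcone, so the step may collapse to the same oxa-Michael addition. The electrolyte may disturb the chiral ion pair. A3 keeps six methyl ethers, two of them on ring A.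
- Comparison: both routes are equal on C3. Alternative 2 may be better on enantiocontrol and on the stability of the precursor. The chosen plan answers with no oxidation-selectivity question, free ring A hydroxyls from the key step, and hydrogenolysis as the end.

**Alternative 3:** The cuts are O1–C2 and C3–C4. Acid would ionise the acetal A7 to a 4-methoxy ortho-quinone methide, which adds across the styryl double bond of the 3-styrylflavone A6 to give the chroman A5.
- Merits: this is the most convergent plan, with two bonds and ring C formed in one step from two fragments of similar size and a shorter longest linear sequence than the chosen route. The trans relationship is transferred from the E alkene. The para-methoxyphenyl group directs oxygen to C2.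
- Weak points: the alkene is conjugated to the electron-poor chromone and is a modest partner for an inverse-demand cycloaddition. A6 can itself react as a diene. Absolute control over a transient oxocarbenium-type species is hard to secure. A5 has the wrong oxidation level at C4, so hydrolysis and oxidation must follow, and seven methyl ethers remain.
- Comparison: the chosen plan is longer and less convergent. It offers instead the correct oxidation level at C4 from the start, a catalytic asymmetric step of a known class, and mild deprotection.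

Key step: step 8

Assumption: the route is written for whichever thiourea, quinidine- or quinine-derived, adds O1 to the face of C2 that gives 2S; either pseudoenantiomer would be used under the same conditions.

## Route

Step 1
Reactants: 1 1-[2,4-bis(benzyloxy)-6-hydroxyphenyl]ethan-1-one; 2 4-(benzyloxy)benzoyl chloride
Product: 3 1-[2,4-bis(benzyloxy)-6-hydroxyphenyl]-3-[4-(benzyloxy)phenyl]propane-1,3-dione
Conditions: LiN(SiMe3)2 (4 equiv), THF, −78 to −10 °C; then 2, −78 °C to rt; aq. HCl
Reagents that add atoms: none
Why: C-acylation of the lithium dianion (phenoxide and ketone enolate) of an ortho-hydroxyacetophenone with an aroyl chloride gives the 1,3-diketone directly, a one-flask variant of the Baker–Venkataraman synthesis; the excess amide base holds the product as its unreactive diketonate, so a second acylation should not occur.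

Step 2
Reactants: 3 1-[2,4-bis(benzyloxy)-6-hydroxyphenyl]-3-[4-(benzyloxy)phenyl]propane-1,3-dione; 4 tert-butyl bromoacetate
Product: 5 tert-butyl 3-[2,4-bis(benzyloxy)-6-hydroxybenzoyl]-4-[4-(benzyloxy)phenyl]-4-oxobutanoate (racemic)
Conditions: K2CO3 (1.2 equiv), acetone, rt to 45 °C
Reagents that add atoms: none
Why: C-alkylation of the beta-diketone monoanion (the most acidic site) with a reactive alpha-halo ester, the acetoacetic-type alkylation used for 3-alkylflavone precursors; the chelated ortho hydroxyl is the least nucleophilic oxygen under carbonate in acetone, and the new stereocentre is racemic and is lost in step 3.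

Step 3
Reactants: 5 tert-butyl 3-[2,4-bis(benzyloxy)-6-hydroxybenzoyl]-4-[4-(benzyloxy)phenyl]-4-oxobutanoate
Product: 7 {5,7-bis(benzyloxy)-2-[4-(benzyloxy)phenyl]-4-oxo-4H-chromen-3-yl}acetic acid, via tert-butyl flavon-3-ylacetate 6 (not isolated)
Conditions: TsOH·H2O (0.2 equiv), toluene, 90 °C
Reagents that add atoms: none
Why: Acid-catalysed cyclodehydration of the ortho-hydroxyaryl 1,3-diketone (hemiketal, loss of water) closes the pyranone with the acetate arm at C3'', and the same acid then cleaves the tert-butyl ester by loss of isobutene; aryl benzyl ethers should tolerate a catalytic sulfonic acid in toluene.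

Step 4
Reactants: 7 {5,7-bis(benzyloxy)-2-[4-(benzyloxy)phenyl]-4-oxo-4H-chromen-3-yl}acetic acid; 8 4-(benzyloxy)benzaldehyde
Product: 9 (2E)-2-{5,7-bis(benzyloxy)-2-[4-(benzyloxy)phenyl]-4-oxo-4H-chromen-3-yl}-3-[4-(benzyloxy)phenyl]prop-2-enoic acid
Conditions: Ac2O, Et3N, 110 °C; then H2O/THF, aq. HCl
Reagents that add atoms: none
Why: Perkin condensation of an arylacetic acid (as its mixed anhydride enolate) with an aromatic aldehyde, followed by acetate elimination; this reaction reliably gives the E 2,3-diarylacrylic acid with the carboxyl group trans to the beta-aryl group, and the chromone is inert to amine and anhydride.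

Step 5
Reactants: 9 (2E)-2-{5,7-bis(benzyloxy)-2-[4-(benzyloxy)phenyl]-4-oxo-4H-chromen-3-yl}-3-[4-(benzyloxy)phenyl]prop-2-enoic acid
Product: 10 (2E)-2-{5,7-bis(benzyloxy)-2-[4-(benzyloxy)phenyl]-4-oxo-4H-chromen-3-yl}-3-[4-(benzyloxy)phenyl]-1-(1H-imidazol-1-yl)prop-2-en-1-one
Conditions: 1,1'-carbonyldiimidazole (1.2 equiv), THF, rt to 45 °C; cold aqueous wash, drying
Reagents that add atoms: 1,1'-carbonyldiimidazole, O=C(n1ccnc1)n1ccnc1
Why: Standard activation of a carboxylic acid as its N-acylimidazole with loss of carbon dioxide; the hindered imidazolide should survive a quick cold wash, which removes the free imidazole that would otherwise protonate the trianion in step 7.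

Step 6
Reactants: 11 dehydroacetic acid
Product: 12 methyl 3,5-dioxohexanoate
Conditions: Mg(OMe)2, MeOH, reflux; aq. HCl
Reagents that add atoms: methanol (delivered as Mg(OMe)2), CO
Why: Methoxide-mediated retro-Claisen deacetylation and lactone opening of the acylpyranone, a known preparation of this diketo ester; the magnesium chelate protects the product from further cleavage.

Step 7
Reactants: 12 methyl 3,5-dioxohexanoate; 10 (2E)-2-{5,7-bis(benzyloxy)-2-[4-(benzyloxy)phenyl]-4-oxo-4H-chromen-3-yl}-3-[4-(benzyloxy)phenyl]-1-(1H-imidazol-1-yl)prop-2-en-1-one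
Product: 13 methyl (8E)-8-{5,7-bis(benzyloxy)-2-[4-(benzyloxy)phenyl]-4-oxo-4H-chromen-3-yl}-9-[4-(benzyloxy)phenyl]-3,5,7-trioxonon-8-enoate
Conditions: 12 (2.2 equiv), LiN(iPr)2 (6.6 equiv), THF, −78 to 0 °C; then 10, −78 to −30 °C; AcOH quench at −78 °C
Reagents that add atoms: none
Why: Acylation of the trianion of a 3,5-diketo ester at its terminal, last-formed and most nucleophilic carbanion (C6) by an acyl imidazole, a known polyanion acylation; 10 has no alpha hydrogen and a hindered beta carbon, so 1,2-addition should prevail, and a second equivalent of trianion absorbs the proton of the more acidic product. Compound 13 would be taken on crude after the cold acidic quench.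

Step 8
Reactants: 13 methyl (8E)-8-{5,7-bis(benzyloxy)-2-[4-(benzyloxy)phenyl]-4-oxo-4H-chromen-3-yl}-9-[4-(benzyloxy)phenyl]-3,5,7-trioxonon-8-enoate
Product: 15 (2E)-2-{5,7-bis(benzyloxy)-2-[4-(benzyloxy)phenyl]-4-oxo-4H-chromen-3-yl}-3-[4-(benzyloxy)phenyl]-1-(2,4,6-trihydroxyphenyl)prop-2-en-1-one, via cyclohexane-1,3,5-trione tautomer 14 (not isolated)
Conditions: Mg(OMe)2 (6 equiv), MeOH/THF, rt to 40 °C, argon; poured into ice-cold 1 M HCl
Reagents that add atoms: none
Why: Mg(OMe)2 should convert 13 into a magnesium-chelated polyenolate in which the triketone is deprotonated at C4 and C6 while the ester carbonyl C1 stays electrophilic; the C6 carbanion, flanked by the C5 and C7 carbonyls, attacks C1, methoxide leaves, and trione 14 enolises at once to the aromatic triol 15. The closest known reaction type is the base-mediated Claisen cyclisation of 3,5,7-triketo esters to 2-acylphloroglucinols, the laboratory counterpart of the chalcone synthase folding. Ring A closes in a 6-exo-trig mode (enolate carbon onto the exocyclic ester C=O), and the C4a–C5 bond is the only skeletal bond formed. No stereocentre is created and the E alkene is not involved. The selectivity needed is Claisen folding over the aldol mode (C2 onto C7) and over lactonisation to a 4-hydroxy-2-pyranone. The substrate secures it because C7 is a hindered, alpha-branched enone carbonyl that is also part of the enolate in strong base, and the anhydrous alkoxide keeps C1 an ester (a carboxylate could fold only by the aldol mode) and reopens any pyranone. Loss of methoxide and aromatisation make the Claisen path irreversible, and benzyl ethers and the 2,3-disubstituted chromone should be inert to Mg(OMe)2 at this temperature. Pouring into excess cold acid takes the chalcone quickly through the pH range of spontaneous ring C closure, which the alpha substituent should slow further.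

Step 9
Reactants: 15 (2E)-2-{5,7-bis(benzyloxy)-2-[4-(benzyloxy)phenyl]-4-oxo-4H-chromen-3-yl}-3-[4-(benzyloxy)phenyl]-1-(2,4,6-trihydroxyphenyl)prop-2-en-1-one
Product: 16 (2S,3R)-2-[4-(benzyloxy)phenyl]-3-{5,7-bis(benzyloxy)-2-[4-(benzyloxy)phenyl]-4-oxo-4H-chromen-3-yl}-5,7-dihydroxy-2,3-dihydro-4H-chromen-4-one
Conditions: 1-[3,5-bis(trifluoromethyl)phenyl]-3-(6'-methoxycinchonan-9-yl)thiourea (10 mol %; the pseudoenantiomer appropriate for 2S, from the 9-epi-quinidine or 9-epi-quinine series), toluene/CH2Cl2, −20 to 0 °C
Reagents that add atoms: none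
Why: Bifunctional amine-thiourea catalysed intramolecular oxa-Michael addition (6-endo-trig) of a 2'-hydroxychalcone: the thiourea binds the ketone, the quinuclidine activates an ortho hydroxyl, and the chiral pocket selects the face of C2 to which O1 adds (2S); both ortho hydroxyls give the same product. C3, alpha to the ketone, equilibrates under the amine to the trans (diequatorial) 3R configuration dictated by C2. The non-polar medium and low temperature should suppress uncatalysed closure and ring reopening.

Step 10
Reactants: 16 (2S,3R)-2-[4-(benzyloxy)phenyl]-3-{5,7-bis(benzyloxy)-2-[4-(benzyloxy)phenyl]-4-oxo-4H-chromen-3-yl}-5,7-dihydroxy-2,3-dihydro-4H-chromen-4-one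
Product: 17 (2S,3R)-5,7-dihydroxy-3-[5,7-dihydroxy-2-(4-hydroxyphenyl)-4-oxo-4H-chromen-3-yl]-2-(4-hydroxyphenyl)-2,3-dihydro-4H-chromen-4-one
Conditions: H2 (1 atm), Pd/C (10 wt %), EtOAc/MeOH, rt
Reagents that add atoms: none
Why: Hydrogenolysis of aryl benzyl ethers under neutral conditions; the cyclic benzylic O1–C2 bond, the hydrogen-bonded C4 ketone and the tetrasubstituted flavone double bond should react much more slowly, and no acid or base is present that could open ring C or epimerise C2.

## Compound list

1 | 1-[2,4-bis(benzyloxy)-6-hydroxyphenyl]ethan-1-one | CC(=O)c1c(O)cc(OCc2ccccc2)cc1OCc1ccccc1 | starting material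
2 | 4-(benzyloxy)benzoyl chloride | O=C(Cl)c1ccc(OCc2ccccc2)cc1 | starting material
3 | 1-[2,4-bis(benzyloxy)-6-hydroxyphenyl]-3-[4-(benzyloxy)phenyl]propane-1,3-dione | O=C(CC(=O)c1ccc(OCc2ccccc2)cc1)c1c(O)cc(OCc2ccccc2)cc1OCc1ccccc1 | intermediate
4 | tert-butyl bromoacetate | CC(C)(C)OC(=O)CBr | starting material
5 | tert-butyl 3-[2,4-bis(benzyloxy)-6-hydroxybenzoyl]-4-[4-(benzyloxy)phenyl]-4-oxobutanoate (racemic) | CC(C)(C)OC(=O)CC(C(=O)c1ccc(OCc2ccccc2)cc1)C(=O)c1c(O)cc(OCc2ccccc2)cc1OCc1ccccc1 | intermediate
6 | tert-butyl {5,7-bis(benzyloxy)-2-[4-(benzyloxy)phenyl]-4-oxo-4H-chromen-3-yl}acetate | CC(C)(C)OC(=O)Cc1c(-c2ccc(OCc3ccccc3)cc2)oc2cc(OCc3ccccc3)cc(OCc3ccccc3)c2c1=O | intermediate (not isolated)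
7 | {5,7-bis(benzyloxy)-2-[4-(benzyloxy)phenyl]-4-oxo-4H-chromen-3-yl}acetic acid | OC(=O)Cc1c(-c2ccc(OCc3ccccc3)cc2)oc2cc(OCc3ccccc3)cc(OCc3ccccc3)c2c1=O | intermediate
8 | 4-(benzyloxy)benzaldehyde | O=Cc1ccc(OCc2ccccc2)cc1 | starting material
9 | (2E)-2-{5,7-bis(benzyloxy)-2-[4-(benzyloxy)phenyl]-4-oxo-4H-chromen-3-yl}-3-[4-(benzyloxy)phenyl]prop-2-enoic acid | OC(=O)/C(=C/c1ccc(OCc2ccccc2)cc1)c1c(-c2ccc(OCc3ccccc3)cc2)oc2cc(OCc3ccccc3)cc(OCc3ccccc3)c2c1=O | intermediate
10 | (2E)-2-{5,7-bis(benzyloxy)-2-[4-(benzyloxy)phenyl]-4-oxo-4H-chromen-3-yl}-3-[4-(benzyloxy)phenyl]-1-(1H-imidazol-1-yl)prop-2-en-1-one | O=C(/C(=C/c1ccc(OCc2ccccc2)cc1)c1c(-c2ccc(OCc3ccccc3)cc2)oc2cc(OCc3ccccc3)cc(OCc3ccccc3)c2c1=O)n1ccnc1 | intermediate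
11 | dehydroacetic acid (3-acetyl-4-hydroxy-6-methyl-2H-pyran-2-one) | CC(=O)C1=C(O)C=C(C)OC1=O | starting material
12 | methyl 3,5-dioxohexanoate | COC(=O)CC(=O)CC(C)=O | intermediate
13 | methyl (8E)-8-{5,7-bis(benzyloxy)-2-[4-(benzyloxy)phenyl]-4-oxo-4H-chromen-3-yl}-9-[4-(benzyloxy)phenyl]-3,5,7-trioxonon-8-enoate | COC(=O)CC(=O)CC(=O)CC(=O)/C(=C/c1ccc(OCc2ccccc2)cc1)c1c(-c2ccc(OCc3ccccc3)cc2)oc2cc(OCc3ccccc3)cc(OCc3ccccc3)c2c1=O | intermediate
14 | 2-[(2E)-2-{5,7-bis(benzyloxy)-2-[4-(benzyloxy)phenyl]-4-oxo-4H-chromen-3-yl}-3-[4-(benzyloxy)phenyl]prop-2-enoyl]cyclohexane-1,3,5-trione | O=C1CC(=O)C(C(=O)/C(=C/c2ccc(OCc3ccccc3)cc2)c2c(-c3ccc(OCc4ccccc4)cc3)oc3cc(OCc4ccccc4)cc(OCc4ccccc4)c3c2=O)C(=O)C1 | intermediate (not isolated)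
15 | (2E)-2-{5,7-bis(benzyloxy)-2-[4-(benzyloxy)phenyl]-4-oxo-4H-chromen-3-yl}-3-[4-(benzyloxy)phenyl]-1-(2,4,6-trihydroxyphenyl)prop-2-en-1-one | Oc1cc(O)c(C(=O)/C(=C/c2ccc(OCc3ccccc3)cc2)c2c(-c3ccc(OCc4ccccc4)cc3)oc3cc(OCc4ccccc4)cc(OCc4ccccc4)c3c2=O)c(O)c1 | intermediate
16 | (2S,3R)-2-[4-(benzyloxy)phenyl]-3-{5,7-bis(benzyloxy)-2-[4-(benzyloxy)phenyl]-4-oxo-4H-chromen-3-yl}-5,7-dihydroxy-2,3-dihydro-4H-chromen-4-one | O=C1c2c(O)cc(O)cc2O[C@H](c2ccc(OCc3ccccc3)cc2)[C@H]1c1c(-c2ccc(OCc3ccccc3)cc2)oc2cc(OCc3ccccc3)cc(OCc3ccccc3)c2c1=O | intermediate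
17 | (2S,3R)-5,7-dihydroxy-3-[5,7-dihydroxy-2-(4-hydroxyphenyl)-4-oxo-4H-chromen-3-yl]-2-(4-hydroxyphenyl)-2,3-dihydro-4H-chromen-4-one (CNP0208264.1) | O=C1c2c(O)cc(O)cc2O[C@H](c2ccc(O)cc2)[C@H]1c1c(-c2ccc(O)cc2)oc2cc(O)cc(O)c2c1=O | target

## Step count and risks

Total step count: 10. Longest linear sequence: 9 steps (steps 1 to 5 and 7 to 10, from 1 to 17); step 6 is a one-step side branch.

**Step 8 (key step).** The most likely failures are folding in the aldol mode (C2 onto C7, giving a resorcylate), lactonisation to a pyranone, or ring C closing unselectively during work-up, because the free triketo ester is poised for several cyclisations and the product chalcone for oxa-Michael addition. Any prematurely closed material could be reopened with cold aqueous KOH and acidified cold. Fallback from 10 to 15, building ring A from a preformed arene instead of folding it: 1,3,5-tris(methoxymethoxy)benzene F1 (from phloroglucinol and chloromethyl methyl ether) would be lithiated between two acetal oxygens with n-BuLi in THF at 0 °C. The aryllithium would be acylated by 10 at −78 °C to give (2E)-2-{5,7-bis(benzyloxy)-2-[4-(benzyloxy)phenyl]-4-oxo-4H-chromen-3-yl}-3-[4-(benzyloxy)phenyl]-1-[2,4,6-tris(methoxymethoxy)phenyl]prop-2-en-1-one F2, and methanolic HCl at room temperature would then release 15.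

**Step 9.** Poor facial selectivity is the main danger: an alpha-heteroaryl chalcone with three free phenols may close in part without the catalyst, and reversible ring opening under the amine would erode the enantiomeric purity. Fallback from 15 to 16 by resolution instead of asymmetric catalysis: closure with NaOAc in ethanol at reflux would give the racemic trans flavanone F3. Preparative chromatography on an amylose tris(3,5-dimethylphenylcarbamate) phase would deliver 16 and its (2R,3S) enantiomer F4, which would be returned to 15 by brief treatment with cold aqueous KOH and cold acidification.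

**Step 7.** Incomplete acylation of the hindered imidazolide, proton transfer that stalls the trianion, or cyclisation of the triketo ester during the quench may occur. Fallback from 10 to 13 through a masked triketide: the dianion (LiN(iPr)2, 2 equiv) of 2,2-dimethyl-6-(2-oxopropyl)-4H-1,3-dioxin-4-one F5 (from 2,2,6-trimethyl-4H-1,3-dioxin-4-one by acetylation of its lithium dienolate) would be acylated at its terminal carbon by 10. This would give 6-[(5E)-5-{5,7-bis(benzyloxy)-2-[4-(benzyloxy)phenyl]-4-oxo-4H-chromen-3-yl}-6-[4-(benzyloxy)phenyl]-2,4-dioxohex-5-en-1-yl]-2,2-dimethyl-4H-1,3-dioxin-4-one F6. Heating F6 in toluene with methanol (retro-[4+2] to the acylketene, trapping by methanol) would release 13 under neutral conditions for immediate use in step 8.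

**Step 2.** Alkylation at the phenol or at an enolate oxygen, or a second alkylation, may compete with the desired C-alkylation. Fallback from 1 to 5 with the order of bond formation reversed: the dianion of 1 (LiN(iPr)2, 2.2 equiv, THF, −78 °C) would be alkylated at carbon by 4 to give tert-butyl 4-[2,4-bis(benzyloxy)-6-hydroxyphenyl]-4-oxobutanoate F7, and F7 would then be acylated with 2 under the conditions of step 1 to reach 5.

**Step 10.** Hydrogenolysis of the benzylic O1–C2 bond or reduction of the C4 carbonyl may accompany debenzylation. Fallback from 16 to 17 by Lewis-acid dealkylation with a cation scavenger: BCl3 and pentamethylbenzene in CH2Cl2 at −78 °C, with no new compound on the way (F0).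

## Further compounds

F1 | step 8 | 1,3,5-tris(methoxymethoxy)benzene | COCOc1cc(OCOC)cc(OCOC)c1
F2 | step 8 | (2E)-2-{5,7-bis(benzyloxy)-2-[4-(benzyloxy)phenyl]-4-oxo-4H-chromen-3-yl}-3-[4-(benzyloxy)phenyl]-1-[2,4,6-tris(methoxymethoxy)phenyl]prop-2-en-1-one | COCOc1cc(OCOC)c(C(=O)/C(=C/c2ccc(OCc3ccccc3)cc2)c2c(-c3ccc(OCc4ccccc4)cc3)oc3cc(OCc4ccccc4)cc(OCc4ccccc4)c3c2=O)c(OCOC)c1
F3 | step 9 | racemic trans-2-[4-(benzyloxy)phenyl]-3-{5,7-bis(benzyloxy)-2-[4-(benzyloxy)phenyl]-4-oxo-4H-chromen-3-yl}-5,7-dihydroxy-2,3-dihydro-4H-chromen-4-one (both enantiomers) | O=C1c2c(O)cc(O)cc2O[C@H](c2ccc(OCc3ccccc3)cc2)[C@H]1c1c(-c2ccc(OCc3ccccc3)cc2)oc2cc(OCc3ccccc3)cc(OCc3ccccc3)c2c1=O.O=C1c2c(O)cc(O)cc2O[C@@H](c2ccc(OCc3ccccc3)cc2)[C@@H]1c1c(-c2ccc(OCc3ccccc3)cc2)oc2cc(OCc3ccccc3)cc(OCc3ccccc3)c2c1=O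
F4 | step 9 | (2R,3S)-2-[4-(benzyloxy)phenyl]-3-{5,7-bis(benzyloxy)-2-[4-(benzyloxy)phenyl]-4-oxo-4H-chromen-3-yl}-5,7-dihydroxy-2,3-dihydro-4H-chromen-4-one | O=C1c2c(O)cc(O)cc2O[C@@H](c2ccc(OCc3ccccc3)cc2)[C@@H]1c1c(-c2ccc(OCc3ccccc3)cc2)oc2cc(OCc3ccccc3)cc(OCc3ccccc3)c2c1=O
F5 | step 7 | 2,2-dimethyl-6-(2-oxopropyl)-4H-1,3-dioxin-4-one | CC(=O)CC1=CC(=O)OC(C)(C)O1
F6 | step 7 | 6-[(5E)-5-{5,7-bis(benzyloxy)-2-[4-(benzyloxy)phenyl]-4-oxo-4H-chromen-3-yl}-6-[4-(benzyloxy)phenyl]-2,4-dioxohex-5-en-1-yl]-2,2-dimethyl-4H-1,3-dioxin-4-one | CC1(C)OC(CC(=O)CC(=O)/C(=C/c2ccc(OCc3ccccc3)cc2)c2c(-c3ccc(OCc4ccccc4)cc3)oc3cc(OCc4ccccc4)cc(OCc4ccccc4)c3c2=O)=CC(=O)O1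
F7 | step 2 | tert-butyl 4-[2,4-bis(benzyloxy)-6-hydroxyphenyl]-4-oxobutanoate | CC(C)(C)OC(=O)CCC(=O)c1c(O)cc(OCc2ccccc2)cc1OCc1ccccc1
F0 | step 10 | none | none
A1 | alternative 1 | (2S,3R)-5,7-dimethoxy-2-(4-methoxyphenyl)-3-{1-(4-methoxyphenyl)-3-[2-(methoxymethoxy)-4,6-dimethoxyphenyl]-1,3-dioxopropan-2-yl}chroman-4-one | O=C1c2c(OC)cc(OC)cc2O[C@H](c2ccc(OC)cc2)[C@H]1C(C(=O)c1ccc(OC)cc1)C(=O)c1c(OCOC)cc(OC)cc1OC
A2 | alternative 1 | 2-{[(1S)-3-(4-methoxybenzoyl)-1-(4-methoxyphenyl)-4-[2-(methoxymethoxy)-4,6-dimethoxyphenyl]-4-oxobut-2-en-1-yl]oxy}-4,6-dimethoxybenzaldehyde | O=Cc1c(OC)cc(OC)cc1O[C@H](c1ccc(OC)cc1)C=C(C(=O)c1ccc(OC)cc1)C(=O)c1c(OCOC)cc(OC)cc1OC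
A3 | alternative 2 | (2S,3R)-2-(4-hydroxyphenyl)-5,7-dimethoxy-3-[5,7-dimethoxy-2-(4-methoxyphenyl)-4-oxo-4H-chromen-3-yl]chroman-4-one | O=C1c2c(OC)cc(OC)cc2O[C@H](c2ccc(O)cc2)[C@H]1c1c(-c2ccc(OC)cc2)oc2cc(OC)cc(OC)c2c1=O
A4 | alternative 2 | 2-[5,7-dimethoxy-2-(4-methoxyphenyl)-4-oxo-4H-chromen-3-yl]-1-(2-hydroxy-4,6-dimethoxyphenyl)-3-(4-hydroxyphenyl)propan-1-one | COc1cc(O)c(C(=O)C(Cc2ccc(O)cc2)c2c(-c3ccc(OC)cc3)oc3cc(OC)cc(OC)c3c2=O)c(OC)c1
A5 | alternative 3 | 2,3-trans-4,5,7-trimethoxy-2-(4-methoxyphenyl)-3-[5,7-dimethoxy-2-(4-methoxyphenyl)-4-oxo-4H-chromen-3-yl]chroman (C4 epimers) | COC1c2c(OC)cc(OC)cc2O[C@H](c2ccc(OC)cc2)[C@H]1c1c(-c2ccc(OC)cc2)oc2cc(OC)cc(OC)c2c1=O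
A6 | alternative 3 | 5,7-dimethoxy-2-(4-methoxyphenyl)-3-[(E)-2-(4-methoxyphenyl)ethenyl]-4H-chromen-4-one | COc1ccc(/C=C/c2c(-c3ccc(OC)cc3)oc3cc(OC)cc(OC)c3c2=O)cc1
A7 | alternative 3 | 2-(dimethoxymethyl)-3,5-dimethoxyphenol | COC(OC)c1c(O)cc(OC)cc1OC
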